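**Strategy.** The carbocycle of the 6H-isochromene-6,8(7H)-dione (numbering O2, C1–C8a) is cut at C6–C7 and C8–C8a. This exposes the 7-methyl-7-acyloxy-6,8-dione as a lactic acid unit (C7, C8) lying between two acyl-transfer sites. In one operation the lithium enolate of the pivaldehyde acetal of (S)-lactic acid is acylated by the lactone carbonyl of a 4-enynyl-2H-pyran-2-one (C6–C7, quaternary 7R centre). The pyranone opens to a formyl dienolate whose C8a closes on the dioxolanone carbonyl (C8–C8a) with loss of pivaldehyde, and CuI then closes the pyran ring. Both precursor lactone rings vanish. Esterification with silyl-protected orsellinoyl chloride, desilylation and allylic oxidation finish the route.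

Key step: step 7

Remark: vinylogous acids and enolates are drawn as one tautomer, and atom labels (C1, O2, C3 … C8a) follow the isochromene numbering of the target throughout.
Assumption: (E)-pent-2-en-4-yn-1-ol (9) is used as the pure E isomer.

**Step 1**
Reactants: 1 (S)-lactic acid; 2 pivaldehyde
Product: 3 (2S,5S)-2-tert-butyl-5-methyl-1,3-dioxolan-4-one
Conditions: TsOH·H2O (cat.), H2SO4 (cat.), pentane, reflux, Dean–Stark trap; crystallization from pentane at −78 °C
Reagents that add atoms: none
Why: Acid-catalysed acetalization under thermodynamic control should favour the cis acetal, in which C5 keeps the lactic acid configuration and C2 is set cis to the methyl group; low-temperature crystallization removes the trans isomer.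

**Step 2**
Reactants: 4 tert-butyl acetate; 5 methyl 3,3-dimethoxypropanoate
Product: 6 tert-butyl 5,5-dimethoxy-3-oxopentanoate
Conditions: LDA (2.2 equiv), 4 (2.2 equiv), THF, −78 °C; then 5, −78 → −30 °C; AcOH quench
Reagents that add atoms: none
Why: Crossed Claisen condensation, in which the excess lithium enolate of tert-butyl acetate acylates at the methyl ester of 5 at low temperature before beta-elimination of methoxide can intervene, the second equivalent deprotonating the product.

**Step 3**
Reactants: 6 tert-butyl 5,5-dimethoxy-3-oxopentanoate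
Product: 7 4-hydroxy-2H-pyran-2-one
Conditions: TFA/CH2Cl2 (1:1), 0 °C → rt
Reagents that add atoms: none
Why: Acid-mediated enol-lactonization: TFA cleaves the tert-butyl ester and ionizes the acetal, the acid closes onto the oxocarbenium ion to a six-membered pseudo-ester, and loss of methanol gives the pyranone, as in the standard cyclization of 3,5-dioxo ester equivalents.

**Step 4**
Reactants: 7 4-hydroxy-2H-pyran-2-one
Product: 8 2-oxo-2H-pyran-4-yl trifluoromethanesulfonate
Conditions: Tf2O, Et3N, CH2Cl2, −78 → 0 °C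
Reagents that add atoms: trifluoromethanesulfonic anhydride, O=S(=O)(OS(=O)(=O)C(F)(F)F)C(F)(F)F
Why: O-Sulfonylation of the vinylogous acid, which 4-hydroxy-2-pyranones are known to undergo at the 4-oxygen.

**Step 5**
Reactants: 9 (E)-pent-2-en-4-yn-1-ol
Product: 10 tert-butyldimethyl{[(E)-pent-2-en-4-yn-1-yl]oxy}silane
Conditions: TBSCl, imidazole, CH2Cl2, rt
Reagents that add atoms: tert-butyldimethylsilyl chloride, CC(C)(C)[Si](C)(C)Cl
Why: Standard silylation of a primary alcohol, which removes the only acidic O–H before the enolate chemistry.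

**Step 6**
Reactants: 8 2-oxo-2H-pyran-4-yl trifluoromethanesulfonate; 10 tert-butyldimethyl{[(E)-pent-2-en-4-yn-1-yl]oxy}silane
Product: 11 4-[(E)-5-(tert-butyldimethylsilyloxy)pent-3-en-1-yn-1-yl]-2H-pyran-2-one
Conditions: PdCl2(PPh3)2 (3 mol %), CuI (5 mol %), Et3N, MeCN, rt
Reagents that add atoms: none
Why: Sonogashira coupling; 4-sulfonyloxy- and 4-halo-2-pyranones are established electrophiles, and a tertiary amine base should not open the pyranone.

**Step 7**
Reactants: 3 (2S,5S)-2-tert-butyl-5-methyl-1,3-dioxolan-4-one; 11 4-[(E)-5-(tert-butyldimethylsilyloxy)pent-3-en-1-yn-1-yl]-2H-pyran-2-one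
Product: 14 (7R)-7-hydroxy-7-methyl-3-[(E)-3-(tert-butyldimethylsilyloxy)prop-1-en-1-yl]-6H-isochromene-6,8(7H)-dione, via ring-opened lithium dienolate 12 (not isolated), via alkynyl vinylogous acid 13 (not isolated)
Conditions: 3 (1.1 equiv), LDA (1.05 equiv), THF, −78 °C; then 11, −78 → 0 °C; AcOH (1.1 equiv); then CuI (10 mol %), MeCN/pH 7 phosphate buffer, rt
Reagents that add atoms: none
Why: Proposed new method: the lithium enolate of 3 adds to the lactone carbonyl of 11 and the adduct collapses by expelling the ring oxygen as a glutaconaldehyde-type dienolate (12, in which the new C6 ketone is masked against a second addition); on warming, C8a of 12 attacks the dioxolanone carbonyl, whose ring oxygen leaves as a hemiacetal alkoxide that sheds pivaldehyde to unveil the 7-OH, the triacylmethane-type anion of 13 being the thermodynamic sink, and CuI then adds the formyl enol oxygen across the alkyne. The closest known chemistry is the Claisen–Dieckmann logic of Staunton–Weinreb and Hauser–Kraus anionic annulations, the conversion of isocoumarins into naphthols by ester enolates, and the C-acylation of lactate-derived dioxolanone enolates; what is new is an alpha-pyrone acting as acyl donor plus latent enolate towards a dioxolanone that is nucleophile and acyl acceptor in turn. The carbocycle closes 6-exo-trig (C8a onto C8; the other nucleophilic carbon, C5, could only give a four-membered ring) and the pyran ring closes 6-endo-dig (O2 onto C3), the established copper-catalysed cycloisomerization of such alkynyl vinylogous acids. C7, the only stereocentre, is set in the first bond formation by the acetal tert-butyl group of 3 (the electrophile enters trans to it, net retention relative to (S)-lactic acid, hence 7R) and is quaternary from then on. The step needs attack at the pyranone carbonyl and not at the O–CH= carbon (the later C1), at C4a or at the enyne: the hard lithium enolate in THF at −78 °C is expected to react through a lithium-bridged six-membered transition state at the carbonyl, the 1,2-adduct fragments irreversibly, C4a is blocked by the alkynyl group, 11 has no acidic C–H to quench the enolate, and the pyranone ring fixes C6 and C8a cis on the C4a=C5 double bond as the second closure requires.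

**Step 8**
Reactants: 15 orsellinic acid (2,4-dihydroxy-6-methylbenzoic acid)
Product: 16 tert-butyldimethylsilyl 2,4-bis(tert-butyldimethylsilyloxy)-6-methylbenzoate
Conditions: TBSCl (3.5 equiv), imidazole, DMF, rt
Reagents that add atoms: tert-butyldimethylsilyl chloride, CC(C)(C)[Si](C)(C)Cl
Why: Exhaustive silylation of both phenols and the acid (silyl ester) at room temperature, mild enough to avoid decarboxylation of the resorcylic acid.

**Step 9**
Reactants: 16 tert-butyldimethylsilyl 2,4-bis(tert-butyldimethylsilyloxy)-6-methylbenzoate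
Product: 17 2,4-bis(tert-butyldimethylsilyloxy)-6-methylbenzoyl chloride
Conditions: (COCl)2, DMF (cat.), CH2Cl2, 0 °C → rt
Reagents that add atoms: oxalyl chloride, O=C(Cl)C(=O)Cl
Why: Vilsmeier-type conversion of a silyl ester into the acid chloride under neutral conditions, which should leave the aryl silyl ethers intact.

**Step 10**
Reactants: 14 (7R)-7-hydroxy-7-methyl-3-[(E)-3-(tert-butyldimethylsilyloxy)prop-1-en-1-yl]-6H-isochromene-6,8(7H)-dione; 17 2,4-bis(tert-butyldimethylsilyloxy)-6-methylbenzoyl chloride
Product: 18 (7R)-7-methyl-6,8-dioxo-3-[(E)-3-(tert-butyldimethylsilyloxy)prop-1-en-1-yl]-7,8-dihydro-6H-isochromen-7-yl 2,4-bis(tert-butyldimethylsilyloxy)-6-methylbenzoate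
Conditions: DMAP (0.3 equiv), Et3N (3 equiv), CH2Cl2, rt → 40 °C
Reagents that add atoms: none
Why: DMAP-catalysed acylation (nucleophilic catalysis) of the tertiary alcohol with the acid chloride; no bond at C7 is broken, so the configuration is kept.

**Step 11**
Reactants: 18 the tris-silyl ester from step 10
Product: 19 (7R)-3-[(E)-3-hydroxyprop-1-en-1-yl]-7-methyl-6,8-dioxo-7,8-dihydro-6H-isochromen-7-yl 2,4-dihydroxy-6-methylbenzoate
Conditions: HF·pyridine, pyridine, THF, 0 °C → rt
Reagents that add atoms: none
Why: Fluoride-mediated desilylation of the two aryl silyl ethers and the allylic silyl ether; buffered HF·pyridine should spare the ester, the enol ether and the base-sensitive bicycle.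

**Step 12**
Reactants: 19 the triol from step 11
Product: 20 (7R)-7-methyl-6,8-dioxo-3-[(E)-3-oxoprop-1-en-1-yl]-7,8-dihydro-6H-isochromen-7-yl 2,4-dihydroxy-6-methylbenzoate (target, CNP0200982.1)
Conditions: MnO2 (activated, excess), EtOAc, rt
Reagents that add atoms: none
Why: Chemoselective MnO2 oxidation of the primary allylic alcohol to the (E)-enal; the ester-deactivated phenols, the ester and the quaternary C7 should not be affected.

**Compound list**
1 | (S)-lactic acid | C[C@H](O)C(=O)O | starting material
2 | pivaldehyde | CC(C)(C)C=O | starting material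
3 | (2S,5S)-2-tert-butyl-5-methyl-1,3-dioxolan-4-one | C[C@@H]1O[C@H](C(C)(C)C)OC1=O | intermediate
4 | tert-butyl acetate | CC(=O)OC(C)(C)C | starting material
5 | methyl 3,3-dimethoxypropanoate | COC(=O)CC(OC)OC | starting material
6 | tert-butyl 5,5-dimethoxy-3-oxopentanoate | COC(OC)CC(=O)CC(=O)OC(C)(C)C | intermediate
7 | 4-hydroxy-2H-pyran-2-one | O=C1C=C(O)C=CO1 | intermediate
8 | 2-oxo-2H-pyran-4-yl trifluoromethanesulfonate | O=C1C=C(OS(=O)(=O)C(F)(F)F)C=CO1 | intermediate
9 | (E)-pent-2-en-4-yn-1-ol | C#C/C=C/CO | starting material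
10 | tert-butyldimethyl{[(E)-pent-2-en-4-yn-1-yl]oxy}silane | C#C/C=C/CO[Si](C)(C)C(C)(C)C | intermediate
11 | 4-[(E)-5-(tert-butyldimethylsilyloxy)pent-3-en-1-yn-1-yl]-2H-pyran-2-one | O=C1C=C(C#C/C=C/CO[Si](C)(C)C(C)(C)C)C=CO1 | intermediate
12 | lithium (1Z,3E)-5-[(2S,5R)-2-tert-butyl-5-methyl-4-oxo-1,3-dioxolan-5-yl]-5-oxo-3-[(E)-5-(tert-butyldimethylsilyloxy)pent-3-en-1-yn-1-yl]penta-1,3-dien-1-olate (ring-opened Claisen adduct, not isolated) | [Li+].[O-]/C=C\C(C#C/C=C/CO[Si](C)(C)C(C)(C)C)=C/C(=O)[C@@]1(C)O[C@H](C(C)(C)C)OC1=O | intermediate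
13 | (3S)-2,3-dihydroxy-3-methyl-4-oxo-6-[(E)-5-(tert-butyldimethylsilyloxy)pent-3-en-1-yn-1-yl]cyclohexa-1,5-diene-1-carbaldehyde (alkynyl vinylogous acid, not isolated; same spatial arrangement at C7 as the target, the descriptor differs only because the C8 enol changes the CIP ranking) | C[C@@]1(O)C(=O)C=C(C#C/C=C/CO[Si](C)(C)C(C)(C)C)C(C=O)=C1O | intermediate
14 | (7R)-7-hydroxy-7-methyl-3-[(E)-3-(tert-butyldimethylsilyloxy)prop-1-en-1-yl]-6H-isochromene-6,8(7H)-dione | C[C@@]1(O)C(=O)C=C2C=C(/C=C/CO[Si](C)(C)C(C)(C)C)OC=C2C1=O | intermediate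
15 | orsellinic acid (2,4-dihydroxy-6-methylbenzoic acid) | Cc1cc(O)cc(O)c1C(=O)O | starting material
16 | tert-butyldimethylsilyl 2,4-bis(tert-butyldimethylsilyloxy)-6-methylbenzoate | Cc1cc(O[Si](C)(C)C(C)(C)C)cc(O[Si](C)(C)C(C)(C)C)c1C(=O)O[Si](C)(C)C(C)(C)C | intermediate
17 | 2,4-bis(tert-butyldimethylsilyloxy)-6-methylbenzoyl chloride | Cc1cc(O[Si](C)(C)C(C)(C)C)cc(O[Si](C)(C)C(C)(C)C)c1C(Cl)=O | intermediate
18 | (7R)-7-methyl-6,8-dioxo-3-[(E)-3-(tert-butyldimethylsilyloxy)prop-1-en-1-yl]-7,8-dihydro-6H-isochromen-7-yl 2,4-bis(tert-butyldimethylsilyloxy)-6-methylbenzoate | Cc1cc(O[Si](C)(C)C(C)(C)C)cc(O[Si](C)(C)C(C)(C)C)c1C(=O)O[C@]1(C)C(=O)C=C2C=C(/C=C/CO[Si](C)(C)C(C)(C)C)OC=C2C1=O | intermediate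
19 | (7R)-3-[(E)-3-hydroxyprop-1-en-1-yl]-7-methyl-6,8-dioxo-7,8-dihydro-6H-isochromen-7-yl 2,4-dihydroxy-6-methylbenzoate | Cc1cc(O)cc(O)c1C(=O)O[C@]1(C)C(=O)C=C2C=C(/C=C/CO)OC=C2C1=O | intermediate
20 | (7R)-7-methyl-6,8-dioxo-3-[(E)-3-oxoprop-1-en-1-yl]-7,8-dihydro-6H-isochromen-7-yl 2,4-dihydroxy-6-methylbenzoate | Cc1cc(O)cc(O)c1C(=O)O[C@]1(C)C(=O)C=C2C=C(/C=C/C=O)OC=C2C1=O | target

**Total step count:** 12
**Longest linear sequence:** 8 steps (steps 2, 3, 4, 6, 7, 10, 11, 12)

**Steps most likely to fail**

1. Step 7 (proposed new method). What may go wrong: the enolate may attack the O–CH= carbon of the pyranone or the enyne instead of the lactone carbonyl, or the stabilized dienolate may be too sluggish for the second acyl transfer. The fallback makes the same two bonds by known enolate C-acylation with an acid chloride followed by a base-induced vinylogous Dieckmann closure. It sets out from 5, 10 and 3 and comes back to the route at 14 (through 13). Crossed Claisen condensation of 5 with the lithium enolate of methyl acetate would give methyl 5,5-dimethoxy-3-oxopentanoate F1. Tf2O with aqueous Me4NOH would give methyl (E)-5,5-dimethoxy-3-(trifluoromethylsulfonyloxy)pent-2-enoate F2. Sonogashira coupling with 10 (PdCl2(PPh3)2, CuI, Et3N) would give methyl (2E,6E)-8-(tert-butyldimethylsilyloxy)-3-(2,2-dimethoxyethyl)octa-2,6-dien-4-ynoate F3. LiOH would give the corresponding acid F4, and 1-chloro-N,N,2-trimethylpropenylamine would give the acid chloride F5. The lithium enolate of 3 would be acylated by F5 at −78 °C, again trans to the tert-butyl group, to give the (2S,5R)-5-acyl dioxolanone F6. LiHMDS in the same flask would deprotonate the gamma-CH2 and close the ring onto the dioxolanone carbonyl with loss of pivaldehyde, giving the acetal-protected vinylogous acid F7. PPTS in wet acetone would unmask the aldehyde to 13, and the CuI stage of step 7 would then give 14.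

2. Step 10. What may go wrong: acyl transfer between a doubly ortho-substituted aroyl chloride and a tertiary alcohol flanked by two carbonyls may be too slow, so that amine-induced degradation of the bicycle competes. The fallback moves the esterification to the monocyclic stage and uses an intramolecular acyl shift. It sets out from 13 (isolated by stopping step 7 before the CuI stage) and 17, and comes back at 18. O-Acylation of the acidic enol oxygen of 13 with 17 (Et3N, CH2Cl2, −20 °C) would give the enol ester F8. Under DMAP this active ester should pass its acyl group to the adjacent tertiary hydroxyl through a five-membered tetrahedral intermediate (O→O acyl migration), giving the 7-O-aroyl vinylogous acid F9. CuI-catalysed cycloisomerization of F9 would give 18.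

3. Step 3. What may go wrong: decarboxylation of the beta-keto acid, or self-condensation of the unmasked formyl ketone, may outrun enol-lactonization. The fallback closes the pyranone ring last, when the acid is a conjugated enynoic acid that cannot decarboxylate. It sets out from 6 and 9 and comes back at 11. Tf2O with aqueous Me4NOH would give tert-butyl (E)-5,5-dimethoxy-3-(trifluoromethylsulfonyloxy)pent-2-enoate F10. Sonogashira coupling with unprotected 9 would give tert-butyl (2E,6E)-3-(2,2-dimethoxyethyl)-8-hydroxyocta-2,6-dien-4-ynoate F11. TFA in CH2Cl2 would cleave the ester, close the acid onto the acetal carbon and eliminate methanol to give 4-[(E)-5-hydroxypent-3-en-1-yn-1-yl]-2H-pyran-2-one F12 (after bicarbonate work-up). TBSCl and imidazole would then give 11.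

**Further compounds**
F1 | step 7 | methyl 5,5-dimethoxy-3-oxopentanoate | COC(=O)CC(=O)CC(OC)OC
F2 | step 7 | methyl (E)-5,5-dimethoxy-3-(trifluoromethylsulfonyloxy)pent-2-enoate | COC(=O)/C=C(/OS(=O)(=O)C(F)(F)F)CC(OC)OC
F3 | step 7 | methyl (2E,6E)-8-(tert-butyldimethylsilyloxy)-3-(2,2-dimethoxyethyl)octa-2,6-dien-4-ynoate | COC(=O)/C=C(/C#C/C=C/CO[Si](C)(C)C(C)(C)C)CC(OC)OC
F4 | step 7 | (2E,6E)-8-(tert-butyldimethylsilyloxy)-3-(2,2-dimethoxyethyl)octa-2,6-dien-4-ynoic acid | OC(=O)/C=C(/C#C/C=C/CO[Si](C)(C)C(C)(C)C)CC(OC)OC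
F5 | step 7 | (2E,6E)-8-(tert-butyldimethylsilyloxy)-3-(2,2-dimethoxyethyl)octa-2,6-dien-4-ynoyl chloride | ClC(=O)/C=C(/C#C/C=C/CO[Si](C)(C)C(C)(C)C)CC(OC)OC
F6 | step 7 | (2S,5R)-2-tert-butyl-5-methyl-5-[(2E,6E)-8-(tert-butyldimethylsilyloxy)-3-(2,2-dimethoxyethyl)octa-2,6-dien-4-ynoyl]-1,3-dioxolan-4-one | C[C@]1(C(=O)/C=C(/C#C/C=C/CO[Si](C)(C)C(C)(C)C)CC(OC)OC)O[C@H](C(C)(C)C)OC1=O
F7 | step 7 | (6S)-3-(dimethoxymethyl)-2,6-dihydroxy-6-methyl-4-[(E)-5-(tert-butyldimethylsilyloxy)pent-3-en-1-yn-1-yl]cyclohexa-2,4-dien-1-one (dimethyl acetal of 13, drawn as the C8 enol) | C[C@@]1(O)C(=O)C=C(C#C/C=C/CO[Si](C)(C)C(C)(C)C)C(C(OC)OC)=C1O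
F8 | step 10 | enol ester of 13 at the C8 oxygen with the 2,4-bis(tert-butyldimethylsilyloxy)-6-methylbenzoyl group | C[C@@]1(O)C(=O)C=C(C#C/C=C/CO[Si](C)(C)C(C)(C)C)C(C=O)=C1OC(=O)c1c(C)cc(O[Si](C)(C)C(C)(C)C)cc1O[Si](C)(C)C(C)(C)C
F9 | step 10 | 7-O-[2,4-bis(tert-butyldimethylsilyloxy)-6-methylbenzoyl] derivative of 13 (tertiary ester, vinylogous acid) | C[C@@]1(OC(=O)c2c(C)cc(O[Si](C)(C)C(C)(C)C)cc2O[Si](C)(C)C(C)(C)C)C(=O)C=C(C#C/C=C/CO[Si](C)(C)C(C)(C)C)C(C=O)=C1O
F10 | step 3 | tert-butyl (E)-5,5-dimethoxy-3-(trifluoromethylsulfonyloxy)pent-2-enoate | CC(C)(C)OC(=O)/C=C(/OS(=O)(=O)C(F)(F)F)CC(OC)OC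
F11 | step 3 | tert-butyl (2E,6E)-3-(2,2-dimethoxyethyl)-8-hydroxyocta-2,6-dien-4-ynoate | CC(C)(C)OC(=O)/C=C(/C#C/C=C/CO)CC(OC)OC
F12 | step 3 | 4-[(E)-5-hydroxypent-3-en-1-yn-1-yl]-2H-pyran-2-one | O=C1C=C(C#C/C=C/CO)C=CO1
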